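**Retrosynthetic overview**
- Both isobutyrates are put on last (C8–O and C9–O acylation of a macrocyclic 8,9-diol), followed by unmasking of the C14 aldehyde.
- The ten-membered carbocycle (second ring) is closed at C9–C10 by a Nozaki–Hiyama–Kishi reaction of a (Z)-iodoalkene onto an α-hydroxy aldehyde.
- The γ-lactone (first ring) is closed at the key C6–O bond by a stereoinvertive lactonisation that turns the easily made 6,7-syn hydroxy ester into the trans-fused lactone.
- C6–C7 comes from an indium Barbier coupling of a neryl-derived (Z)-enal/iodoalkene fragment with a D-glyceraldehyde-derived 2-(bromomethyl)acrylate; C8 comes from the chiral pool.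

Assumption: the SMILES defines the target as the (6R,7S,8S,9S) isomer in germacrane numbering, which is used for all atom labels below (lactone O on C6, C11 on C7, esters on C8 and C9, CHO = C14 on C10, methyl C15 on C4), with C3 cis to C6 across C4=C5 and C2 cis to C9 across C1=C10.

**Step 1**
Reactants: 1 (2Z)-3,7-dimethylocta-2,6-dien-1-yl acetate (neryl acetate)
Product: 3 (2Z)-3-methyl-6-oxohex-2-en-1-yl acetate, via ozonide 2 (not isolated)
Conditions: O3 (1.0 equiv), CH2Cl2, −78 °C; then Me2S, −78 °C to rt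
Reagents that add atoms: ozone, [O-][O+]=O
Why: Ozonolysis with reductive work-up cleaves the electron-rich isopropylidene alkene selectively because the other alkene is deactivated by the allylic acetate, and no stereocenter is formed while the Z alkene is untouched.

**Step 2**
Reactants: 3 (2Z)-3-methyl-6-oxohex-2-en-1-yl acetate; 4 (triphenylphosphoranylidene)acetaldehyde
Product: 5 (2Z,6E)-3-methyl-8-oxoocta-2,6-dien-1-yl acetate
Conditions: toluene, 80 °C
Reagents that add atoms: none
Why: Wittig olefination with the formyl-stabilised ylide adds C10 and C14 and gives the E enal under thermodynamic control.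

**Step 3**
Reactants: 5 (2Z,6E)-3-methyl-8-oxoocta-2,6-dien-1-yl acetate
Product: 6 (2Z,6Z)-7-iodo-3-methyl-8-oxoocta-2,6-dien-1-yl acetate
Conditions: I2, K2CO3, DMAP (20 mol%), THF/H2O (1:1), rt
Reagents that add atoms: iodine, II
Why: Baylis–Hillman-type α-iodination (DMAP conjugate addition, iodination of the enolate, E1cB loss of DMAP) gives the Z α-iodoenal, in which iodine marks the future C9 position cis to C2 and the formyl group is trans to C2 as in the target.

**Step 4**
Reactants: 6 (2Z,6Z)-7-iodo-3-methyl-8-oxoocta-2,6-dien-1-yl acetate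
Product: 8 (2Z,6Z)-7-iodo-8,8-dimethoxy-3-methylocta-2,6-dien-1-ol, via acetal acetate 7 (not isolated)
Conditions: HC(OMe)3, PPTS (5 mol%), MeOH, rt; then K2CO3, rt
Reagents that add atoms: trimethyl orthoformate, COC(OC)OC
Why: Acid-catalysed acetalisation masks C14 for the organometallic steps and K2CO3-catalysed transesterification in the same flask removes the allylic acetate without touching the alkenyl iodide or either Z alkene.

**Step 5**
Reactants: 8 (2Z,6Z)-7-iodo-8,8-dimethoxy-3-methylocta-2,6-dien-1-ol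
Product: 9 (2Z,6Z)-7-iodo-8,8-dimethoxy-3-methylocta-2,6-dienal
Conditions: TEMPO (10 mol%), PhI(OAc)2, CH2Cl2, rt
Reagents that add atoms: none
Why: TEMPO-catalysed oxidation converts the primary allylic alcohol into the neral-type Z enal (C6 aldehyde) without Z/E isomerisation.

**Step 6**
Reactants: 10 (4R)-2,2-dimethyl-1,3-dioxolane-4-carbaldehyde; 11 methyl prop-2-enoate (methyl acrylate)
Product: 12 methyl 2-{[(4R)-2,2-dimethyl-1,3-dioxolan-4-yl](hydroxy)methyl}prop-2-enoate (both carbinol epimers)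
Conditions: DABCO (0.5 equiv), dioxane/H2O (1:1), rt, 48 h
Reagents that add atoms: none
Why: Morita–Baylis–Hillman reaction of the activated α-alkoxy aldehyde joins C7 to C11; the new carbinol centre is erased in the next step and C8 comes unchanged from the chiral pool.

**Step 7**
Reactants: 12 methyl 2-{[(4R)-2,2-dimethyl-1,3-dioxolan-4-yl](hydroxy)methyl}prop-2-enoate
Product: 13 methyl (2Z)-2-(bromomethyl)-3-[(4S)-2,2-dimethyl-1,3-dioxolan-4-yl]prop-2-enoate
Conditions: NBS, Me2S, CH2Cl2, 0 °C to rt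
Reagents that add atoms: N-bromosuccinimide, BrN1C(=O)CCC1=O
Why: Corey–Kim-type activation of the allylic alcohol and SN2′ delivery of bromide give the thermodynamically favoured Z allyl bromide (dioxolane cis to CH2Br) under conditions that spare the acetonide.

**Step 8**
Reactants: 9 (2Z,6Z)-7-iodo-8,8-dimethoxy-3-methylocta-2,6-dienal; 13 methyl (2Z)-2-(bromomethyl)-3-[(4S)-2,2-dimethyl-1,3-dioxolan-4-yl]prop-2-enoate
Product: 14 methyl (3S,4S,5Z,9Z)-3-[(4S)-2,2-dimethyl-1,3-dioxolan-4-yl]-4-hydroxy-10-iodo-11,11-dimethoxy-6-methyl-2-methylideneundeca-5,9-dienoate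
Conditions: indium powder (1.5 equiv), THF/H2O (3:1), rt
Reagents that add atoms: none
Why: Indium-mediated Barbier allylation through a closed chair transition state with the Z γ-substituent axial gives the 6,7-syn homoallylic alcohol, and C7 is set by allylic 1,3-strain control from C8 (C8–H eclipsing the alkene, aldehyde approaching anti to the C8–C9 bond), which places C11 and O8 anti as in the target.

**Step 9**
Reactants: 14 methyl (3S,4S,5Z,9Z)-3-[(4S)-2,2-dimethyl-1,3-dioxolan-4-yl]-4-hydroxy-10-iodo-11,11-dimethoxy-6-methyl-2-methylideneundeca-5,9-dienoate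
Product: 17 (4S,5R)-4-[(4S)-2,2-dimethyl-1,3-dioxolan-4-yl]-5-[(1Z,5Z)-6-iodo-7,7-dimethoxy-2-methylhepta-1,5-dien-1-yl]-3-methylideneoxolan-2-one, via allylic fluorosulfate 15 (not isolated), via methoxylactonium fluorosulfate 16 (not isolated)
Conditions: SO2F2 (balloon), Et3N (2.5 equiv), MeCN, −20 °C to rt
Reagents that add atoms: none
Why: Proposed new method: sulfuryl fluoride turns the allylic C6 hydroxyl into fluorosulfate 15, which is displaced from the rear by the carbonyl oxygen of the methyl ester (5-exo) to give lactonium ion 16 that Et3N demethylates, so the C6–O bond forms with inversion and the 6,7-syn adduct becomes the trans-fused (6R) lactone, an outcome an ion-pair pathway would also favour because the C5 and C8 substituents avoid each other; the closest known reaction types are SO2F2-mediated dehydroxylative substitution of alcohols and the lactonisation of γ-sulfonyloxy esters by carbonyl participation with loss of the O-alkyl group.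

**Step 10**
Reactants: 17 (4S,5R)-4-[(4S)-2,2-dimethyl-1,3-dioxolan-4-yl]-5-[(1Z,5Z)-6-iodo-7,7-dimethoxy-2-methylhepta-1,5-dien-1-yl]-3-methylideneoxolan-2-one
Product: 18 (4R,5R)-4-[(1S)-1,2-dihydroxyethyl]-5-[(1Z,5Z)-6-iodo-7,7-dimethoxy-2-methylhepta-1,5-dien-1-yl]-3-methylideneoxolan-2-one
Conditions: PPTS (20 mol%), MeOH, 40 °C
Reagents that add atoms: none
Why: Acid-catalysed transketalisation in methanol removes the terminal acetonide while the dimethyl acetal only undergoes degenerate exchange and no stereocenter is touched.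

**Step 11**
Reactants: 18 (4R,5R)-4-[(1S)-1,2-dihydroxyethyl]-5-[(1Z,5Z)-6-iodo-7,7-dimethoxy-2-methylhepta-1,5-dien-1-yl]-3-methylideneoxolan-2-one
Product: 19 (2S)-2-hydroxy-2-{(2R,3R)-2-[(1Z,5Z)-6-iodo-7,7-dimethoxy-2-methylhepta-1,5-dien-1-yl]-4-methylidene-5-oxooxolan-3-yl}acetaldehyde
Conditions: TEMPO (10 mol%), PhI(OAc)2 (1.1 equiv), CH2Cl2, 0 °C to rt; used crude
Reagents that add atoms: none
Why: TEMPO-catalysed oxidation is selective for the primary hydroxyl over the secondary C8 hydroxyl and gives the C9 aldehyde, which is carried on at once to avoid epimerisation at C8.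

**Step 12**
Reactants: 19 (2S)-2-hydroxy-2-{(2R,3R)-2-[(1Z,5Z)-6-iodo-7,7-dimethoxy-2-methylhepta-1,5-dien-1-yl]-4-methylidene-5-oxooxolan-3-yl}acetaldehyde
Product: 20 (3aR,4S,5S,6E,10Z,11aR)-6-(dimethoxymethyl)-4,5-dihydroxy-10-methyl-3-methylidene-3a,4,5,8,9,11a-hexahydrocyclodeca[b]furan-2(3H)-one
Conditions: CrCl2 (8 equiv), NiCl2 (2 mol%), DMSO/THF (3:1), rt, 2 mM, slow addition
Reagents that add atoms: none
Why: Nozaki–Hiyama–Kishi macrocyclisation transfers the alkenyl group from iodine via nickel to chromium with retention of geometry and adds the C10–Cr bond to the aldehyde, ring closure being favoured by the two cis alkenes and the trans lactone, while chelation of the aldehyde by the C8 trivalent chromium alkoxide directs attack anti to C7 (Cram chelate) to give the 8,9-threo (9S) diol.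

**Step 13**
Reactants: 20 (3aR,4S,5S,6E,10Z,11aR)-6-(dimethoxymethyl)-4,5-dihydroxy-10-methyl-3-methylidene-3a,4,5,8,9,11a-hexahydrocyclodeca[b]furan-2(3H)-one; 21 2-methylpropanoic anhydride (isobutyric anhydride)
Product: 22 (3aS,4S,5S,6E,10Z,11aR)-6-(dimethoxymethyl)-10-methyl-3-methylidene-2-oxo-2,3,3a,4,5,8,9,11a-octahydrocyclodeca[b]furan-4,5-diyl bis(2-methylpropanoate)
Conditions: Et3N, DMAP (20 mol%), CH2Cl2, rt
Reagents that add atoms: none
Why: DMAP-catalysed acylation esterifies both secondary hydroxyls without affecting any stereocenter, and acyl migration between O8 and O9 is harmless because both esters are identical.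

**Step 14**
Reactants: 22 (3aS,4S,5S,6E,10Z,11aR)-6-(dimethoxymethyl)-10-methyl-3-methylidene-2-oxo-2,3,3a,4,5,8,9,11a-octahydrocyclodeca[b]furan-4,5-diyl bis(2-methylpropanoate)
Product: 23 (3aS,4S,5S,6E,10Z,11aR)-6-formyl-10-methyl-3-methylidene-2-oxo-2,3,3a,4,5,8,9,11a-octahydrocyclodeca[b]furan-4,5-diyl bis(2-methylpropanoate)
Conditions: 1 M aq. HCl, THF, 0 °C
Reagents that add atoms: water, O
Why: Mild aqueous acid hydrolyses the allylic dimethyl acetal to the conjugated aldehyde, whose geometry (CHO trans to C2) is the thermodynamically favoured one, while the lactone and the isobutyrates survive.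

**Compound list**
1 | (2Z)-3,7-dimethylocta-2,6-dien-1-yl acetate (neryl acetate) | CC(=O)OC/C=C(C)\CCC=C(C)C | starting material
2 | (2Z)-5-(5,5-dimethyl-1,2,4-trioxolan-3-yl)-3-methylpent-2-en-1-yl acetate (ozonide, racemic at the ring carbon) | CC(=O)OC/C=C(C)\CCC1OOC(C)(C)O1 | intermediate
3 | (2Z)-3-methyl-6-oxohex-2-en-1-yl acetate | CC(=O)OC/C=C(C)\CCC=O | intermediate
4 | (triphenylphosphoranylidene)acetaldehyde | O=CC=P(c1ccccc1)(c1ccccc1)c1ccccc1 | starting material
5 | (2Z,6E)-3-methyl-8-oxoocta-2,6-dien-1-yl acetate | CC(=O)OC/C=C(C)\CC/C=C/C=O | intermediate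
6 | (2Z,6Z)-7-iodo-3-methyl-8-oxoocta-2,6-dien-1-yl acetate | CC(=O)OC/C=C(C)\CC/C=C(\I)C=O | intermediate
7 | (2Z,6Z)-7-iodo-8,8-dimethoxy-3-methylocta-2,6-dien-1-yl acetate | CC(=O)OC/C=C(C)\CC/C=C(\I)C(OC)OC | intermediate
8 | (2Z,6Z)-7-iodo-8,8-dimethoxy-3-methylocta-2,6-dien-1-ol | OC/C=C(C)\CC/C=C(\I)C(OC)OC | intermediate
9 | (2Z,6Z)-7-iodo-8,8-dimethoxy-3-methylocta-2,6-dienal | O=C/C=C(C)\CC/C=C(\I)C(OC)OC | intermediate
10 | (4R)-2,2-dimethyl-1,3-dioxolane-4-carbaldehyde (D-glyceraldehyde acetonide) | O=C[C@H]1COC(C)(C)O1 | starting material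
11 | methyl prop-2-enoate | C=CC(=O)OC | starting material
12 | methyl 2-{[(4R)-2,2-dimethyl-1,3-dioxolan-4-yl](hydroxy)methyl}prop-2-enoate (both carbinol epimers) | COC(=O)C(=C)C(O)[C@H]1COC(C)(C)O1 | intermediate
13 | methyl (2Z)-2-(bromomethyl)-3-[(4S)-2,2-dimethyl-1,3-dioxolan-4-yl]prop-2-enoate | COC(=O)/C(CBr)=C/[C@H]1COC(C)(C)O1 | intermediate
14 | methyl (3S,4S,5Z,9Z)-3-[(4S)-2,2-dimethyl-1,3-dioxolan-4-yl]-4-hydroxy-10-iodo-11,11-dimethoxy-6-methyl-2-methylideneundeca-5,9-dienoate | C=C(C(=O)OC)[C@@H]([C@@H](O)/C=C(/C)CC/C=C(\I)C(OC)OC)[C@H]1COC(C)(C)O1 | intermediate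
15 | methyl (3R,4S,5Z,9Z)-3-[(4S)-2,2-dimethyl-1,3-dioxolan-4-yl]-4-[(fluorosulfonyl)oxy]-10-iodo-11,11-dimethoxy-6-methyl-2-methylideneundeca-5,9-dienoate | C=C(C(=O)OC)[C@@H]([C@@H](OS(=O)(=O)F)/C=C(/C)CC/C=C(\I)C(OC)OC)[C@H]1COC(C)(C)O1 | intermediate
16 | (4S,5R)-4-[(4S)-2,2-dimethyl-1,3-dioxolan-4-yl]-5-[(1Z,5Z)-6-iodo-7,7-dimethoxy-2-methylhepta-1,5-dien-1-yl]-2-methoxy-3-methylidene-4,5-dihydro-3H-furan-1-ium fluorosulfate | C=C1C(=[O+]C)O[C@H](/C=C(/C)CC/C=C(\I)C(OC)OC)[C@H]1[C@H]2COC(C)(C)O2.[O-]S(=O)(=O)F | intermediate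
17 | (4S,5R)-4-[(4S)-2,2-dimethyl-1,3-dioxolan-4-yl]-5-[(1Z,5Z)-6-iodo-7,7-dimethoxy-2-methylhepta-1,5-dien-1-yl]-3-methylideneoxolan-2-one | C=C1C(=O)O[C@H](/C=C(/C)CC/C=C(\I)C(OC)OC)[C@H]1[C@H]2COC(C)(C)O2 | intermediate
18 | (4R,5R)-4-[(1S)-1,2-dihydroxyethyl]-5-[(1Z,5Z)-6-iodo-7,7-dimethoxy-2-methylhepta-1,5-dien-1-yl]-3-methylideneoxolan-2-one | C=C1C(=O)O[C@H](/C=C(/C)CC/C=C(\I)C(OC)OC)[C@H]1[C@H](O)CO | intermediate
19 | (2S)-2-hydroxy-2-{(2R,3R)-2-[(1Z,5Z)-6-iodo-7,7-dimethoxy-2-methylhepta-1,5-dien-1-yl]-4-methylidene-5-oxooxolan-3-yl}acetaldehyde | C=C1C(=O)O[C@H](/C=C(/C)CC/C=C(\I)C(OC)OC)[C@H]1[C@H](O)C=O | intermediate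
20 | (3aR,4S,5S,6E,10Z,11aR)-6-(dimethoxymethyl)-4,5-dihydroxy-10-methyl-3-methylidene-3a,4,5,8,9,11a-hexahydrocyclodeca[b]furan-2(3H)-one | C=C1C(=O)O[C@@H]2/C=C(/C)CC/C=C(/C(OC)OC)[C@H](O)[C@@H](O)[C@@H]12 | intermediate
21 | 2-methylpropanoic anhydride | CC(C)C(=O)OC(=O)C(C)C | starting material
22 | (3aS,4S,5S,6E,10Z,11aR)-6-(dimethoxymethyl)-10-methyl-3-methylidene-2-oxo-2,3,3a,4,5,8,9,11a-octahydrocyclodeca[b]furan-4,5-diyl bis(2-methylpropanoate) | C=C1C(=O)O[C@@H]2/C=C(/C)CC/C=C(/C(OC)OC)[C@H](OC(=O)C(C)C)[C@@H](OC(=O)C(C)C)[C@@H]12 | intermediate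
23 | (3aS,4S,5S,6E,10Z,11aR)-6-formyl-10-methyl-3-methylidene-2-oxo-2,3,3a,4,5,8,9,11a-octahydrocyclodeca[b]furan-4,5-diyl bis(2-methylpropanoate) | C=C1C(=O)O[C@@H]2/C=C(/C)CC/C=C(/C=O)[C@H](OC(=O)C(C)C)[C@@H](OC(=O)C(C)C)[C@@H]12 | target

**Step count**
Total step count: 14. Longest linear sequence: 12 steps (steps 1–5 and 8–14, from neryl acetate); steps 6–7 make the second fragment.

**Three steps most likely to fail**

Step 9, the proposed new lactonisation. It could lose to base-promoted transesterification with retention (cis-lactone), to fluoride substitution or elimination at the allylic fluorosulfate, or to participation by a dioxolane oxygen. The fallback uses known chemistry, sets out from 14 and comes back at 17. The methyl ester is saponified (LiOH, THF/H2O, 0 °C, acidified cold to pH 5) to (3S,4S,5Z,9Z)-3-[(4S)-2,2-dimethyl-1,3-dioxolan-4-yl]-4-hydroxy-10-iodo-11,11-dimethoxy-6-methyl-2-methylideneundeca-5,9-dienoic acid F1. This is closed at once by Mitsunobu lactonisation (PPh3, DIAD, THF, −20 °C), which forms the same C6–O bond with inversion.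

Step 12, the ring closure. Oligomerisation is met by dilution, but the C9 configuration rests on chelation control inside a forming ten-membered ring and may come out wrong or mixed. The fallback sets out from 19 and comes back at 20. The closure is accepted as it comes, giving (3aR,4S,5R,6E,10Z,11aR)-6-(dimethoxymethyl)-4,5-dihydroxy-10-methyl-3-methylidene-3a,4,5,8,9,11a-hexahydrocyclodeca[b]furan-2(3H)-one F2 (alone or mixed with 20). The allylic C9 carbinol is oxidised selectively (MnO2, CH2Cl2, rt) to (3aR,4S,6Z,10Z,11aR)-6-(dimethoxymethyl)-4-hydroxy-10-methyl-3-methylidene-3a,4,8,9-tetrahydrocyclodeca[b]furan-2,5(3H,11aH)-dione F3. C9 is then reset by reagent-controlled reduction with (S)-Me-CBS [(S)-2-methyl-CBS-oxazaborolidine, 20 mol%] and catecholborane in toluene at −78 °C; the catalyst enantiomer is chosen on the assumption that the alkenyl group acts as the large substituent.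

Step 8, the Barbier coupling. The 6,7-syn outcome is reliable, but the facial selectivity at C7 relies on substrate control from the acetonide and could be low or reversed. The fallback sets out from 13 (with 9) and comes back at 14. Bromide 13 is converted (B2pin2, Pd2(dba)3 2.5 mol%, toluene, 50 °C) into methyl (2E)-3-[(4S)-2,2-dimethyl-1,3-dioxolan-4-yl]-2-[(4,4,5,5-tetramethyl-1,3,2-dioxaborolan-2-yl)methyl]prop-2-enoate F4. This isolated allylboronate is added to 9 under chiral phosphoric acid catalysis with (R)- or (S)-TRIP [3,3′-bis(2,4,6-triisopropylphenyl)-1,1′-binaphthyl-2,2′-diyl hydrogen phosphate, 5 mol%] in toluene at −30 °C, then worked up with water. The closed chair transition state keeps the syn relationship and the catalyst enantiomer, chosen by screening, sets the face.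

**Further compounds**
F1 | step 9 | (3S,4S,5Z,9Z)-3-[(4S)-2,2-dimethyl-1,3-dioxolan-4-yl]-4-hydroxy-10-iodo-11,11-dimethoxy-6-methyl-2-methylideneundeca-5,9-dienoic acid | C=C(C(=O)O)[C@@H]([C@@H](O)/C=C(/C)CC/C=C(\I)C(OC)OC)[C@H]1COC(C)(C)O1
F2 | step 12 | (3aR,4S,5R,6E,10Z,11aR)-6-(dimethoxymethyl)-4,5-dihydroxy-10-methyl-3-methylidene-3a,4,5,8,9,11a-hexahydrocyclodeca[b]furan-2(3H)-one | C=C1C(=O)O[C@@H]2/C=C(/C)CC/C=C(/C(OC)OC)[C@@H](O)[C@@H](O)[C@@H]12
F3 | step 12 | (3aR,4S,6Z,10Z,11aR)-6-(dimethoxymethyl)-4-hydroxy-10-methyl-3-methylidene-3a,4,8,9-tetrahydrocyclodeca[b]furan-2,5(3H,11aH)-dione | C=C1C(=O)O[C@@H]2/C=C(/C)CC/C=C(/C(OC)OC)C(=O)[C@@H](O)[C@@H]12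
F4 | step 8 | methyl (2E)-3-[(4S)-2,2-dimethyl-1,3-dioxolan-4-yl]-2-[(4,4,5,5-tetramethyl-1,3,2-dioxaborolan-2-yl)methyl]prop-2-enoate | COC(=O)/C(CB1OC(C)(C)C(C)(C)O1)=C/[C@H]2COC(C)(C)O2
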